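Everything rests on cutting ring C of the flavanone at C3–C4. C4 is attached to the aromatic carbon C4a and C2 hangs on the phenolic oxygen O1 of the same ring A, so both atoms can carry a vinyl group and be joined by ring-closing metathesis. In one operation this closes the pyran ring as a (2S)-flav-3-ene that already bears the apigenin unit at C6 and leaves C4 as a benzylic alkene carbon, ready for hydration and oxidation to the ketone. The precursor is a hexa-MOM-protected 8-arylapigenin whose aryl ring carries a vinyl group ortho to an (S)-1-arylallyl ether; its C2 stereocentre comes from an iridium-catalysed allylic etherification.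

Key step: step 12

Remark 1: the target structure leaves the hindered C6–C8'' biaryl axis undefined; the route does not control it, so compounds 11–21 are carried as mixtures of rotamers about this axis.
Remark 2: the (Sa,Sc,Sc) ligand in step 11 is assigned from the usual sense of induction for O-nucleophiles on aryl-substituted allyl carbonates; a model reaction should confirm it, and the mirror-image ligand is used otherwise.

**Step 1**
Reactants: 1 apigenin
Product: 2 5,7-bis(methoxymethoxy)-2-[4-(methoxymethoxy)phenyl]-4H-chromen-4-one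
Conditions: NaH (4 equiv), MOMCl (4 equiv), DMF, 0 °C → rt
Reagents that add atoms: chloromethyl methyl ether (MOMCl), COCCl
Why: Williamson-type O-alkylation of the three sodium phenoxides, NaH being needed to engage the hydrogen-bonded 5-OH.

**Step 2**
Reactants: 2 5,7-bis(methoxymethoxy)-2-[4-(methoxymethoxy)phenyl]-4H-chromen-4-one
Product: 3 8-iodo-5,7-bis(methoxymethoxy)-2-[4-(methoxymethoxy)phenyl]-4H-chromen-4-one
Conditions: NIS (1.1 equiv), DMF, 25–50 °C, dark
Reagents that add atoms: N-iodosuccinimide, O=C1CCC(=O)N1I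
Why: Electrophilic aromatic iodination, which for 5,7-dialkoxyflavones with O5 alkylated prefers C8 over the more crowded C6, under neutral conditions that spare the acetals.

**Step 3**
Reactants: 4 phloroglucinol
Product: 5 3,5-bis(methoxymethoxy)phenol
Conditions: MOMCl (2.0 equiv), i-Pr2NEt (2.2 equiv), THF/DMF, 0 °C → rt; chromatography
Reagents that add atoms: chloromethyl methyl ether (MOMCl), COCCl
Why: Statistical O-alkylation of a threefold-symmetric triphenol, from which the bis-ether should be separable from the mono- and tris-ethers (the mono-ether can be recycled).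

**Step 4**
Reactants: 5 3,5-bis(methoxymethoxy)phenol
Product: 6 [3,5-bis(methoxymethoxy)phenoxy]tri(propan-2-yl)silane
Conditions: TIPSCl, imidazole, DMF, rt
Reagents that add atoms: chlorotri(propan-2-yl)silane (TIPSCl), CC(C)[Si](Cl)(C(C)C)C(C)C
Why: Standard silylation of the one free phenol, giving a bulky, non-directing and butyllithium-tolerant cap on the oxygen that will become O1.

**Step 5**
Reactants: 6 [3,5-bis(methoxymethoxy)phenoxy]tri(propan-2-yl)silane; 3 8-iodo-5,7-bis(methoxymethoxy)-2-[4-(methoxymethoxy)phenyl]-4H-chromen-4-one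
Product: 10 8-[4-hydroxy-2,6-bis(methoxymethoxy)phenyl]-5,7-bis(methoxymethoxy)-2-[4-(methoxymethoxy)phenyl]-4H-chromen-4-one (biaryl phenol), via aryllithium 7 (not isolated), via arylzinc chloride 8 (not isolated), via silyl ether biaryl 9 (not isolated)
Conditions: n-BuLi, THF, 0 °C; ZnCl2, 0 °C → rt; 3, Pd2(dba)3 (2.5 mol%), RuPhos (10 mol%), THF/NMP, 70 °C; aq. NH4Cl; then TBAF, THF, rt; aq. NH4Cl
Reagents that add atoms: none
Why: Directed ortho-metalation at the carbon flanked by both MOM ethers, Li→Zn exchange and Negishi coupling with a bulky dialkylbiarylphosphine suited to tetra-ortho-substituted biaryls (the arylzinc ignores the chromone carbonyl), after which fluoride cleaves only the aryl silyl ether.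

**Step 6**
Reactants: 10 8-[4-hydroxy-2,6-bis(methoxymethoxy)phenyl]-5,7-bis(methoxymethoxy)-2-[4-(methoxymethoxy)phenyl]-4H-chromen-4-one
Product: 11 8-[3-formyl-4-hydroxy-2,6-bis(methoxymethoxy)phenyl]-5,7-bis(methoxymethoxy)-2-[4-(methoxymethoxy)phenyl]-4H-chromen-4-one
Conditions: MgCl2 (3 equiv), Et3N (6 equiv), (CH2O)n (10 equiv), THF, 65 °C
Reagents that add atoms: paraformaldehyde (as formaldehyde), C=O
Why: Magnesium-phenoxide-directed ortho-formylation (Casnati–Skattebøl), in which the two positions ortho to the free OH are equivalent by the symmetry of that ring and the para position is blocked, so only one constitutional isomer can form.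

**Step 7**
Reactants: 11 8-[3-formyl-4-hydroxy-2,6-bis(methoxymethoxy)phenyl]-5,7-bis(methoxymethoxy)-2-[4-(methoxymethoxy)phenyl]-4H-chromen-4-one
Product: 12 8-[3-ethenyl-4-hydroxy-2,6-bis(methoxymethoxy)phenyl]-5,7-bis(methoxymethoxy)-2-[4-(methoxymethoxy)phenyl]-4H-chromen-4-one
Conditions: Ph3PCH3Br (3 equiv), KOtBu (3 equiv), THF, 0 °C → rt
Reagents that add atoms: methyltriphenylphosphonium bromide, C[P+](c1ccccc1)(c1ccccc1)c1ccccc1.[Br-]
Why: Wittig methylenation, chemoselective because the aldehyde is far more electrophilic than the vinylogous-ester carbonyl of the chromone, with excess ylide covering the phenolic proton.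

**Step 8**
Reactants: 13 methyl (E)-3-(4-hydroxyphenyl)prop-2-enoate
Product: 14 methyl (E)-3-[4-(methoxymethoxy)phenyl]prop-2-enoate
Conditions: MOMCl, i-Pr2NEt, CH2Cl2, 0 °C → rt
Reagents that add atoms: chloromethyl methyl ether (MOMCl), COCCl
Why: Routine O-alkylation of an unhindered phenol.

**Step 9**
Reactants: 14 methyl (E)-3-[4-(methoxymethoxy)phenyl]prop-2-enoate
Product: 15 (E)-3-[4-(methoxymethoxy)phenyl]prop-2-en-1-ol
Conditions: i-Bu2AlH (2.2 equiv), CH2Cl2, −78 → 0 °C; aq. potassium sodium tartrate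
Reagents that add atoms: none
Why: 1,2-Reduction of a cinnamate ester by DIBAL-H, which leaves the conjugated E alkene and the acetal untouched.

**Step 10**
Reactants: 15 (E)-3-[4-(methoxymethoxy)phenyl]prop-2-en-1-ol
Product: 16 methyl (E)-3-[4-(methoxymethoxy)phenyl]prop-2-en-1-yl carbonate
Conditions: ClCO2Me, pyridine, CH2Cl2, 0 °C
Reagents that add atoms: methyl chloroformate, COC(=O)Cl
Why: Acylation of a primary allylic alcohol to the linear carbonate, the standard electrophile for iridium-catalysed allylic substitution.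

**Step 11**
Reactants: 12 8-[3-ethenyl-4-hydroxy-2,6-bis(methoxymethoxy)phenyl]-5,7-bis(methoxymethoxy)-2-[4-(methoxymethoxy)phenyl]-4H-chromen-4-one; 16 methyl (E)-3-[4-(methoxymethoxy)phenyl]prop-2-en-1-yl carbonate
Product: 17 8-[3-ethenyl-2,6-bis(methoxymethoxy)-4-({(1S)-1-[4-(methoxymethoxy)phenyl]prop-2-en-1-yl}oxy)phenyl]-5,7-bis(methoxymethoxy)-2-[4-(methoxymethoxy)phenyl]-4H-chromen-4-one
Conditions: [Ir(cod)Cl]2 (2 mol%), (Sa,Sc,Sc)-O,O'-(1,1'-binaphthalene-2,2'-diyl) N,N-bis(1-phenylethyl)phosphoramidite (4 mol%), n-PrNH2 pre-activation; K3PO4, THF, rt → 40 °C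
Reagents that add atoms: none
Why: Iridium-catalysed asymmetric allylic etherification, in which the phenoxide attacks the aryl-substituted terminus of the allyl complex of the cyclometalated iridium phosphoramidite on the face set by the ligand, fixing C2 as (S); 2-vinylphenols are established nucleophiles for this reaction.

**Step 12**
Reactants: 17 8-[3-ethenyl-2,6-bis(methoxymethoxy)-4-({(1S)-1-[4-(methoxymethoxy)phenyl]prop-2-en-1-yl}oxy)phenyl]-5,7-bis(methoxymethoxy)-2-[4-(methoxymethoxy)phenyl]-4H-chromen-4-one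
Product: 18 8-{(2S)-5,7-bis(methoxymethoxy)-2-[4-(methoxymethoxy)phenyl]-2H-chromen-6-yl}-5,7-bis(methoxymethoxy)-2-[4-(methoxymethoxy)phenyl]-4H-chromen-4-one
Conditions: second-generation Grubbs catalyst RuCl2(=CHPh)(SIMes)(PCy3) (5 mol%), 1,4-benzoquinone (10 mol%), CH2Cl2 (5 mM), 40 °C
Reagents that add atoms: none
Why: The ruthenium benzylidene exchanges onto the less hindered vinyl group of the allylic ether, the new alkylidene adds [2+2] across the neighbouring styrene, and the ruthenacyclobutane cycloreverts to release ethylene and the C3=C4 bond. The closest known reaction is ring-closing metathesis of 2-vinylphenyl allyl ethers to 2H-chromenes. Ring C closes as a six-membered ring with an endocyclic cis alkene, between two terminal alkenes already held ortho to each other on ring A through O1 and C4a, and loss of ethylene makes the closure irreversible. No stereocentre is created; C2 from step 11 is allylic to the new alkene but none of its bonds is touched, and benzoquinone suppresses ruthenium hydride alkene migration that could erase it. The step needs chemoselectivity for the two monosubstituted alkenes, which the trisubstituted, electron-poor and ring-bound C2''=C3'' bond of the flavone secures by being inert, and it needs ring closure over dimerisation, which high dilution secures.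

**Step 13**
Reactants: 18 8-{(2S)-5,7-bis(methoxymethoxy)-2-[4-(methoxymethoxy)phenyl]-2H-chromen-6-yl}-5,7-bis(methoxymethoxy)-2-[4-(methoxymethoxy)phenyl]-4H-chromen-4-one
Product: 19 8-{(2S)-4-hydroxy-5,7-bis(methoxymethoxy)-2-[4-(methoxymethoxy)phenyl]-3,4-dihydro-2H-chromen-6-yl}-5,7-bis(methoxymethoxy)-2-[4-(methoxymethoxy)phenyl]-4H-chromen-4-one (C4 epimers)
Conditions: Co(acac)2 (20 mol%), PhSiH3 (2.5 equiv), O2 (1 atm), THF, rt
Reagents that add atoms: dioxygen, O=O
Why: Mukaiyama hydration, in which a cobalt hydride transfers hydrogen to C3 to give the C4 radical stabilised by ring A, which captures O2 and is reduced to the alcohol; the C4 configuration is irrelevant because it is oxidised next, and any ketone formed is already the product of step 14.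

**Step 14**
Reactants: 19 8-{(2S)-4-hydroxy-5,7-bis(methoxymethoxy)-2-[4-(methoxymethoxy)phenyl]-3,4-dihydro-2H-chromen-6-yl}-5,7-bis(methoxymethoxy)-2-[4-(methoxymethoxy)phenyl]-4H-chromen-4-one
Product: 20 8-{(2S)-5,7-bis(methoxymethoxy)-2-[4-(methoxymethoxy)phenyl]-4-oxo-3,4-dihydro-2H-chromen-6-yl}-5,7-bis(methoxymethoxy)-2-[4-(methoxymethoxy)phenyl]-4H-chromen-4-one
Conditions: Dess–Martin periodinane (1.5 equiv), pyridine, CH2Cl2, 0 °C → rt
Reagents that add atoms: none
Why: Dess–Martin oxidation of a secondary benzylic alcohol, buffered with pyridine so that neither the acetals nor the ionisable benzylic C–O bonds meet acid, and free of any base that could open the flavanone.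

**Step 15**
Reactants: 20 8-{(2S)-5,7-bis(methoxymethoxy)-2-[4-(methoxymethoxy)phenyl]-4-oxo-3,4-dihydro-2H-chromen-6-yl}-5,7-bis(methoxymethoxy)-2-[4-(methoxymethoxy)phenyl]-4H-chromen-4-one
Product: 21 8-[(2S)-5,7-dihydroxy-2-(4-hydroxyphenyl)-4-oxo-3,4-dihydro-2H-chromen-6-yl]-5,7-dihydroxy-2-(4-hydroxyphenyl)-4H-chromen-4-one (CNP0154104.1)
Conditions: 3 M aq. HCl, MeOH/THF, 45 °C
Reagents that add atoms: none
Why: Acid-catalysed acetal methanolysis should remove all six MOM groups in one operation, and acidic rather than basic conditions avoid the retro-oxa-Michael ring opening that would racemise C2.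

**Compound list**

1 | apigenin | O=c1cc(-c2ccc(O)cc2)oc2cc(O)cc(O)c12 | starting material
2 | 5,7-bis(methoxymethoxy)-2-[4-(methoxymethoxy)phenyl]-4H-chromen-4-one | COCOc1ccc(-c2cc(=O)c3c(OCOC)cc(OCOC)cc3o2)cc1 | intermediate
3 | 8-iodo-5,7-bis(methoxymethoxy)-2-[4-(methoxymethoxy)phenyl]-4H-chromen-4-one | COCOc1ccc(-c2cc(=O)c3c(OCOC)cc(OCOC)c(I)c3o2)cc1 | intermediate
4 | phloroglucinol | Oc1cc(O)cc(O)c1 | starting material
5 | 3,5-bis(methoxymethoxy)phenol | COCOc1cc(O)cc(OCOC)c1 | intermediate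
6 | [3,5-bis(methoxymethoxy)phenoxy]tri(propan-2-yl)silane | COCOc1cc(O[Si](C(C)C)(C(C)C)C(C)C)cc(OCOC)c1 | intermediate
7 | [2,6-bis(methoxymethoxy)-4-(triisopropylsilyloxy)phenyl]lithium | [Li]c1c(OCOC)cc(O[Si](C(C)C)(C(C)C)C(C)C)cc1OCOC | intermediate
8 | [2,6-bis(methoxymethoxy)-4-(triisopropylsilyloxy)phenyl]zinc chloride | Cl[Zn]c1c(OCOC)cc(O[Si](C(C)C)(C(C)C)C(C)C)cc1OCOC | intermediate
9 | 8-[2,6-bis(methoxymethoxy)-4-(triisopropylsilyloxy)phenyl]-5,7-bis(methoxymethoxy)-2-[4-(methoxymethoxy)phenyl]-4H-chromen-4-one | COCOc1ccc(-c2cc(=O)c3c(OCOC)cc(OCOC)c(-c4c(OCOC)cc(O[Si](C(C)C)(C(C)C)C(C)C)cc4OCOC)c3o2)cc1 | intermediate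
10 | 8-[4-hydroxy-2,6-bis(methoxymethoxy)phenyl]-5,7-bis(methoxymethoxy)-2-[4-(methoxymethoxy)phenyl]-4H-chromen-4-one | COCOc1ccc(-c2cc(=O)c3c(OCOC)cc(OCOC)c(-c4c(OCOC)cc(O)cc4OCOC)c3o2)cc1 | intermediate
11 | 8-[3-formyl-4-hydroxy-2,6-bis(methoxymethoxy)phenyl]-5,7-bis(methoxymethoxy)-2-[4-(methoxymethoxy)phenyl]-4H-chromen-4-one | COCOc1ccc(-c2cc(=O)c3c(OCOC)cc(OCOC)c(-c4c(OCOC)c(C=O)c(O)cc4OCOC)c3o2)cc1 | intermediate
12 | 8-[3-ethenyl-4-hydroxy-2,6-bis(methoxymethoxy)phenyl]-5,7-bis(methoxymethoxy)-2-[4-(methoxymethoxy)phenyl]-4H-chromen-4-one | COCOc1ccc(-c2cc(=O)c3c(OCOC)cc(OCOC)c(-c4c(OCOC)c(C=C)c(O)cc4OCOC)c3o2)cc1 | intermediate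
13 | methyl (E)-3-(4-hydroxyphenyl)prop-2-enoate | COC(=O)/C=C/c1ccc(O)cc1 | starting material
14 | methyl (E)-3-[4-(methoxymethoxy)phenyl]prop-2-enoate | COC(=O)/C=C/c1ccc(OCOC)cc1 | intermediate
15 | (E)-3-[4-(methoxymethoxy)phenyl]prop-2-en-1-ol | OC/C=C/c1ccc(OCOC)cc1 | intermediate
16 | methyl (E)-3-[4-(methoxymethoxy)phenyl]prop-2-en-1-yl carbonate | COC(=O)OC/C=C/c1ccc(OCOC)cc1 | intermediate
17 | 8-[3-ethenyl-2,6-bis(methoxymethoxy)-4-({(1S)-1-[4-(methoxymethoxy)phenyl]prop-2-en-1-yl}oxy)phenyl]-5,7-bis(methoxymethoxy)-2-[4-(methoxymethoxy)phenyl]-4H-chromen-4-one | C=C[C@@H](c1ccc(OCOC)cc1)Oc1cc(OCOC)c(-c2c(OCOC)cc(OCOC)c3c(=O)cc(-c4ccc(OCOC)cc4)oc23)c(OCOC)c1C=C | intermediate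
18 | 8-{(2S)-5,7-bis(methoxymethoxy)-2-[4-(methoxymethoxy)phenyl]-2H-chromen-6-yl}-5,7-bis(methoxymethoxy)-2-[4-(methoxymethoxy)phenyl]-4H-chromen-4-one | C1=C[C@@H](c2ccc(OCOC)cc2)Oc2cc(OCOC)c(-c3c(OCOC)cc(OCOC)c4c(=O)cc(-c5ccc(OCOC)cc5)oc34)c(OCOC)c21 | intermediate
19 | 8-{(2S)-4-hydroxy-5,7-bis(methoxymethoxy)-2-[4-(methoxymethoxy)phenyl]-3,4-dihydro-2H-chromen-6-yl}-5,7-bis(methoxymethoxy)-2-[4-(methoxymethoxy)phenyl]-4H-chromen-4-one (C4 epimers) | OC1C[C@@H](c2ccc(OCOC)cc2)Oc2cc(OCOC)c(-c3c(OCOC)cc(OCOC)c4c(=O)cc(-c5ccc(OCOC)cc5)oc34)c(OCOC)c21 | intermediate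
20 | 8-{(2S)-5,7-bis(methoxymethoxy)-2-[4-(methoxymethoxy)phenyl]-4-oxo-3,4-dihydro-2H-chromen-6-yl}-5,7-bis(methoxymethoxy)-2-[4-(methoxymethoxy)phenyl]-4H-chromen-4-one | O=C1C[C@@H](c2ccc(OCOC)cc2)Oc2cc(OCOC)c(-c3c(OCOC)cc(OCOC)c4c(=O)cc(-c5ccc(OCOC)cc5)oc34)c(OCOC)c21 | intermediate
21 | 8-[(2S)-5,7-dihydroxy-2-(4-hydroxyphenyl)-4-oxo-3,4-dihydro-2H-chromen-6-yl]-5,7-dihydroxy-2-(4-hydroxyphenyl)-4H-chromen-4-one | O=C1C[C@@H](c2ccc(O)cc2)Oc2cc(O)c(-c3c(O)cc(O)c4c(=O)cc(-c5ccc(O)cc5)oc34)c(O)c21 | target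

**Step count and risks**

Total step count: 15. Longest linear sequence: 10 steps (3, 4, 5, 6, 7, 11, 12, 13, 14, 15).

Steps most likely to fail:

1. Step 5. The coupling creates a biaryl with four ortho oxygen substituents. Transmetalation and reductive elimination at palladium may be too slow, so that protonation of the arylzinc and reduction of the iodide take over. The fallback reverses the polarity of the coupling; it sets out from 3 and 6 and comes back at 9, which is desilylated to 10 as in step 5. Iodide 3 would be borylated (B2pin2, PdCl2(dppf), KOAc, dioxane, 90 °C) to 5,7-bis(methoxymethoxy)-2-[4-(methoxymethoxy)phenyl]-8-(4,4,5,5-tetramethyl-1,3,2-dioxaborolan-2-yl)-4H-chromen-4-one F1. Silyl ether 6 would be lithiated as in step 5 and quenched with I2 to give [4-iodo-3,5-bis(methoxymethoxy)phenoxy]tri(propan-2-yl)silane F2. Suzuki–Miyaura coupling of the two (Pd(OAc)2, SPhos, K3PO4, toluene/H2O, 90 °C) should then give 9; flavone 8-boronates are established partners for hindered biflavonoid couplings.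

2. Step 11. The product is an electron-rich benzylic allylic ether that may re-ionise at iridium, eroding the enantiomeric purity or leaking to the linear ether. The fallback gives up catalyst control and resolves at the flavanone stage; it sets out from 12 and 16 and comes back at 20. The etherification would be run with the racemic ligand to give racemic 8-[3-ethenyl-2,6-bis(methoxymethoxy)-4-({1-[4-(methoxymethoxy)phenyl]prop-2-en-1-yl}oxy)phenyl]-5,7-bis(methoxymethoxy)-2-[4-(methoxymethoxy)phenyl]-4H-chromen-4-one F3. The conditions of steps 12 to 14 would carry it through the racemic flav-3-ene F4 and the racemic flavan-4-ol F5 to the racemic hexa-MOM flavanone F6. Kinetic resolution of F6 by asymmetric transfer hydrogenation (RuCl(p-cymene)[(R,R)-TsDPEN], HCO2H/Et3N, rt, to just over half conversion) should reduce the (2R) ketone to the cis-(2R,4R)-flavan-4-ol F7. The antipode of the catalyst is chosen from the usual aryl ketone model. Unreacted (2S)-20 would be recovered by chromatography. Kinetic resolution of racemic flavanones by transfer hydrogenation is known chemistry.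

3. Step 13. Hydrogen-atom transfer to the flavone enone, net hydrogenation of the chromene, or abstraction of the doubly activated C2–H may compete with oxygen capture at C4. The fallback replaces the radical hydration by a metal-catalysed Markovnikov hydroboration; it sets out from 18 and comes back at 19. Chromene 18 would be treated with catecholborane and [Rh(cod)2]BF4/dppb (THF, 0 °C → rt), which places boron on the benzylic carbon and gives 2-{(2S)-6-[flavon-8-yl]flavan-4-yl}-1,3,2-benzodioxaborole F8, all MOM groups retained. Oxidation with NaBO3·4H2O (THF/H2O, rt) should then give 19.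

**Further compounds**

F1 | step 5 | 5,7-bis(methoxymethoxy)-2-[4-(methoxymethoxy)phenyl]-8-(4,4,5,5-tetramethyl-1,3,2-dioxaborolan-2-yl)-4H-chromen-4-one | COCOc1ccc(-c2cc(=O)c3c(OCOC)cc(OCOC)c(B4OC(C)(C)C(C)(C)O4)c3o2)cc1
F2 | step 5 | [4-iodo-3,5-bis(methoxymethoxy)phenoxy]tri(propan-2-yl)silane | COCOc1cc(O[Si](C(C)C)(C(C)C)C(C)C)cc(OCOC)c1I
F3 | step 11 | racemic 8-[3-ethenyl-2,6-bis(methoxymethoxy)-4-({1-[4-(methoxymethoxy)phenyl]prop-2-en-1-yl}oxy)phenyl]-5,7-bis(methoxymethoxy)-2-[4-(methoxymethoxy)phenyl]-4H-chromen-4-one | C=CC(c1ccc(OCOC)cc1)Oc1cc(OCOC)c(-c2c(OCOC)cc(OCOC)c3c(=O)cc(-c4ccc(OCOC)cc4)oc23)c(OCOC)c1C=C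
F4 | step 11 | racemic 8-{5,7-bis(methoxymethoxy)-2-[4-(methoxymethoxy)phenyl]-2H-chromen-6-yl}-5,7-bis(methoxymethoxy)-2-[4-(methoxymethoxy)phenyl]-4H-chromen-4-one | C1=CC(c2ccc(OCOC)cc2)Oc2cc(OCOC)c(-c3c(OCOC)cc(OCOC)c4c(=O)cc(-c5ccc(OCOC)cc5)oc34)c(OCOC)c21
F5 | step 11 | racemic 8-{4-hydroxy-5,7-bis(methoxymethoxy)-2-[4-(methoxymethoxy)phenyl]-3,4-dihydro-2H-chromen-6-yl}-5,7-bis(methoxymethoxy)-2-[4-(methoxymethoxy)phenyl]-4H-chromen-4-one | OC1CC(c2ccc(OCOC)cc2)Oc2cc(OCOC)c(-c3c(OCOC)cc(OCOC)c4c(=O)cc(-c5ccc(OCOC)cc5)oc34)c(OCOC)c21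
F6 | step 11 | racemic 8-{5,7-bis(methoxymethoxy)-2-[4-(methoxymethoxy)phenyl]-4-oxo-3,4-dihydro-2H-chromen-6-yl}-5,7-bis(methoxymethoxy)-2-[4-(methoxymethoxy)phenyl]-4H-chromen-4-one | O=C1CC(c2ccc(OCOC)cc2)Oc2cc(OCOC)c(-c3c(OCOC)cc(OCOC)c4c(=O)cc(-c5ccc(OCOC)cc5)oc34)c(OCOC)c21
F7 | step 11 | 8-{(2R,4R)-4-hydroxy-5,7-bis(methoxymethoxy)-2-[4-(methoxymethoxy)phenyl]-3,4-dihydro-2H-chromen-6-yl}-5,7-bis(methoxymethoxy)-2-[4-(methoxymethoxy)phenyl]-4H-chromen-4-one | O[C@@H]1C[C@H](c2ccc(OCOC)cc2)Oc2cc(OCOC)c(-c3c(OCOC)cc(OCOC)c4c(=O)cc(-c5ccc(OCOC)cc5)oc34)c(OCOC)c21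
F8 | step 13 | 8-{(2S)-4-(1,3,2-benzodioxaborol-2-yl)-5,7-bis(methoxymethoxy)-2-[4-(methoxymethoxy)phenyl]-3,4-dihydro-2H-chromen-6-yl}-5,7-bis(methoxymethoxy)-2-[4-(methoxymethoxy)phenyl]-4H-chromen-4-one | C1(B2Oc3ccccc3O2)C[C@@H](c2ccc(OCOC)cc2)Oc2cc(OCOC)c(-c3c(OCOC)cc(OCOC)c4c(=O)cc(-c5ccc(OCOC)cc5)oc34)c(OCOC)c21
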